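**Plan**

1. Numbering used below: ring atoms C1 (stereocentre) to C14, with C3=C4 (Z, methyl on C4), C7=C8 (acid on C8) and C11=C12 (E, methyl on C12); C15 is the side-chain carbon on C1 and C16 its methylene.
2. Retrosynthesis: the C8 acid comes from its ethyl ester and C14–H from C14–CO2H; the ring bond C14–C1 and the C15=C16 methylene are then cut together (retro-Ireland–Claisen) to an 18-membered allylic lactone. This is opened at the lactone C–O, then at C1–C2 (alkenyl–allyl coupling), C7=C8 (HWE), C8–C9 (alkylation) and C13–C14 (Johnson–Claisen).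
3. Enabling feature: C1 is an sp3 ring carbon that carries the exocyclic 1,1-disubstituted alkene C15=C16 and is bonded to the ring methylene C14, so C14–C1–C15=C16 is a pent-4-enoic acid (Claisen) retron once C14 bears a carboxyl.
4. Forward: an open C2–C14 chain is assembled from commercial pieces and closed to the 18-membered lactone, which is contracted to the 14-membered carbocycle, the only ring and the last one formed; the helper carboxyl is then removed.
5. Stereochemistry: C1 from the chiral boron controller in the ring contraction; C3=C4 (Z) from neryl acetate, C7=C8 (E) from the HWE reaction, C11=C12 (E) from the Johnson–Claisen chair.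

Key step: step 12

Assumption: one enantiomer of the diazaborolidine controller is taken to deliver the target's (R) configuration at C1 through the chair transition state; both are equally available, and the one required is chosen by trial.

**Step 1**
Reactants: 1 3-(tert-butyldimethylsilyloxy)propanal; 2 isopropenylmagnesium bromide
Product: 3 5-(tert-butyldimethylsilyloxy)-2-methylpent-1-en-3-ol (racemic)
Conditions: THF, −78 → 0 °C; aq. NH4Cl
Reagents that add atoms: none
Why: Grignard 1,2-addition to the aldehyde gives the secondary allylic alcohol, whose configuration is irrelevant because the carbinol carbon becomes sp2 in step 2.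

**Step 2**
Reactants: 3 5-(tert-butyldimethylsilyloxy)-2-methylpent-1-en-3-ol; 4 trimethyl orthoacetate
Product: 5 methyl (4E)-7-(tert-butyldimethylsilyloxy)-4-methylhept-4-enoate
Conditions: EtCO2H (cat.), 110 °C, MeOH distilled off
Reagents that add atoms: none
Why: Johnson–Claisen rearrangement through a chair transition state with the CH2CH2OTBS group equatorial should set the E geometry of C11=C12 and deliver C13–C14 plus the helper carboxyl carbon.

**Step 3**
Reactants: 5 methyl (4E)-7-(tert-butyldimethylsilyloxy)-4-methylhept-4-enoate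
Product: 6 methyl (4E)-7-hydroxy-4-methylhept-4-enoate
Conditions: TBAF, THF, 0 °C → rt
Reagents that add atoms: none
Why: Fluoride-mediated desilylation of a primary TBS ether, to which the ester and the alkene are inert.

**Step 4**
Reactants: 6 methyl (4E)-7-hydroxy-4-methylhept-4-enoate
Product: 7 methyl (4E)-7-iodo-4-methylhept-4-enoate
Conditions: I2, PPh3, imidazole, CH2Cl2, 0 °C
Reagents that add atoms: iodine II
Why: Garegg–Samuelsson (Appel-type) iodination of a primary alcohol proceeds by SN2 displacement of the alkoxyphosphonium group and leaves the trisubstituted alkene untouched.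

**Step 5**
Reactants: 7 methyl (4E)-7-iodo-4-methylhept-4-enoate; 8 triethyl phosphonoacetate
Product: 9 1-ethyl 9-methyl (5E)-2-(diethoxyphosphoryl)-6-methylnon-5-enedioate
Conditions: 8 (2 equiv), NaH, DMF, 0 → 55 °C
Reagents that add atoms: none
Why: C-alkylation of the sodium phosphonoacetate with a primary iodide (SN2) forms C8–C9; excess phosphonate suppresses double alkylation.

**Step 6**
Reactants: 10 neryl acetate
Product: 12 (2Z)-3-methyl-6-oxohex-2-en-1-yl acetate, via secondary ozonide 11 (not isolated)
Conditions: O3 (1.0 equiv), CH2Cl2, −78 °C; then Me2S, −78 °C → rt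
Reagents that add atoms: ozone [O-][O+]=O
Why: Chemoselective ozonolysis cleaves the electron-rich 6,7-alkene in preference to the 2,3-alkene deactivated by the allylic acetate, so the Z geometry of the future C3=C4 bond is carried through unchanged.

**Step 7**
Reactants: 9 1-ethyl 9-methyl (5E)-2-(diethoxyphosphoryl)-6-methylnon-5-enedioate; 12 (2Z)-3-methyl-6-oxohex-2-en-1-yl acetate
Product: 13 ethyl (2E,6Z)-8-acetoxy-2-[(3E)-7-methoxy-4-methyl-7-oxohept-3-en-1-yl]-6-methylocta-2,6-dienoate
Conditions: LiCl, DBU, MeCN, 0 °C → rt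
Reagents that add atoms: none
Why: Horner–Wadsworth–Emmons olefination under Masamune–Roush conditions with an α-alkyl phosphonoacetate should give mainly the E enoate (ester trans to the C6 chain) by reversible addition and thermodynamic control, and the mild base spares the acetate.

**Step 8**
Reactants: 14 5-bromo-2-methylpent-2-ene; 15 prop-2-yn-1-ol
Product: 18 (2Z)-2-(4-methylpent-3-en-1-yl)-3-(tributylstannyl)prop-2-en-1-ol, via homoprenylmagnesium bromide 16 (not isolated), via alkenylmagnesium alkoxide 17 (not isolated)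
Conditions: 14, Mg, THF; then 15 (0.33 equiv), CuI (10 mol %), THF/Et2O, −10 °C → rt; then Bu3SnCl, 0 °C → rt; aq. NH4Cl
Reagents that add atoms: tributyltin chloride CCCC[Sn](Cl)(CCCC)CCCC
Why: Copper-catalysed, alkoxide-directed anti-carbomagnesiation of propargyl alcohol places the alkyl group on the inner carbon and magnesium cis to CH2O in a five-membered chelate, and stannylation with retention fixes the Z alkenylstannane.

**Step 9**
Reactants: 13 ethyl (2E,6Z)-8-acetoxy-2-[(3E)-7-methoxy-4-methyl-7-oxohept-3-en-1-yl]-6-methylocta-2,6-dienoate; 18 (2Z)-2-(4-methylpent-3-en-1-yl)-3-(tributylstannyl)prop-2-en-1-ol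
Product: 19 ethyl (2E,6Z,9Z)-10-(hydroxymethyl)-2-[(3E)-7-methoxy-4-methyl-7-oxohept-3-en-1-yl]-6,14-dimethylpentadeca-2,6,9,13-tetraenoate
Conditions: Pd2(dba)3 (3 mol %), LiCl (3 equiv), DMF, 25–40 °C
Reagents that add atoms: none
Why: Stille-type coupling of an allylic acetate with an alkenylstannane joins C1 to the primary allyl terminus C2; the alkenyl geometry is retained and the Z geometry of C3=C4 should persist because syn/anti exchange would need a tertiary σ-allylpalladium species.

**Step 10**
Reactants: 19 ethyl (2E,6Z,9Z)-10-(hydroxymethyl)-2-[(3E)-7-methoxy-4-methyl-7-oxohept-3-en-1-yl]-6,14-dimethylpentadeca-2,6,9,13-tetraenoate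
Product: 20 (4E,8E,12Z,15Z)-8-(ethoxycarbonyl)-16-(hydroxymethyl)-4,12,20-trimethylhenicosa-4,8,12,15,19-pentaenoic acid
Conditions: LiOH (1.2 equiv), THF/H2O, 0 °C → rt; then cold 1 M HCl
Reagents that add atoms: lithium hydroxide [Li+].[OH-]
Why: Chemoselective saponification, since the unhindered saturated methyl ester should hydrolyse far faster than the conjugated, α-branched ethyl enoate.

**Step 11**
Reactants: 20 (4E,8E,12Z,15Z)-8-(ethoxycarbonyl)-16-(hydroxymethyl)-4,12,20-trimethylhenicosa-4,8,12,15,19-pentaenoic acid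
Product: 21 ethyl (3Z,6Z,10E,14E)-7,15-dimethyl-3-(4-methylpent-3-en-1-yl)-18-oxo-1-oxacyclooctadeca-3,6,10,14-tetraene-11-carboxylate
Conditions: MNBA, DMAP, CH2Cl2, rt, slow addition (final ca. 1 mM)
Reagents that add atoms: none
Why: Shiina macrolactonisation of a hydroxy acid with an unhindered primary allylic alcohol under high dilution should close the 18-membered lactone, which is the temporary ring for the key step.

**Step 12**
Reactants: 21 ethyl (3Z,6Z,10E,14E)-7,15-dimethyl-3-(4-methylpent-3-en-1-yl)-18-oxo-1-oxacyclooctadeca-3,6,10,14-tetraene-11-carboxylate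
Product: 24 (3E,7E,11Z,14S)-7-(ethoxycarbonyl)-3,11-dimethyl-14-(6-methylhepta-1,5-dien-2-yl)cyclotetradeca-3,7,11-triene-1-carboxylic acid (either configuration at the carboxyl-bearing carbon), via boron ketene acetal 22 (not isolated), via acyloxyborane 23 (not isolated)
Conditions: C2-symmetric 1,2-diphenylethylenediamine bis[3,5-bis(trifluoromethyl)benzenesulfonamide] (2.2 equiv, the enantiomer that delivers acid 24), BBr3, CH2Cl2, rt, then evaporation; 21, 1,2,2,6,6-pentamethylpiperidine, CH2Cl2, −78 → 4 °C, 48 h; pH 7 buffer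
Reagents that add atoms: none
Why: Soft enolisation of the only enolisable ester (the lactone; the enoate has no α-hydrogen) by the chiral B–Br reagent and the hindered amine gives boron ketene acetal 22, which on warming undergoes a concerted [3,3]-sigmatropic shift in which C14 bonds to C1 while the allylic C16–O bond breaks and C15=C16 appears. The closest known reaction type is the enantioselective Ireland–Claisen rearrangement of achiral allylic esters through chiral boron enolates, including its use for contracting macrocyclic lactones to carbocycles. The 14-membered ring is closed by transannular C–C bond formation inside the 18-membered lactone through a six-centre chair transition state (a sigmatropic ring contraction that expels C15, C16, the ester oxygen and the carbonyl carbon from the ring), so no exo/endo descriptor applies. C1 is controlled by the reagent: the C2-symmetric sulfonamide ligand on boron shields one face of the ketene acetal and the chair relays this choice to one face of the (Z)-C1=C15 alkene, whereas C14 follows the enolate geometry and is erased in step 13. The step needs chair over boat selectivity, which the homoprenyl group on the central allyl carbon C15 secures because it would eclipse the boron-bearing oxygen in a boat, and bond formation at C1 only, which the concerted pathway guarantees.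

**Step 13**
Reactants: 24 (3E,7E,11Z,14S)-7-(ethoxycarbonyl)-3,11-dimethyl-14-(6-methylhepta-1,5-dien-2-yl)cyclotetradeca-3,7,11-triene-1-carboxylic acid
Product: 26 ethyl (1E,5Z,8R,11E)-5,11-dimethyl-8-(6-methylhepta-1,5-dien-2-yl)cyclotetradeca-1,5,11-triene-1-carboxylate, via thiohydroxamate ester 25 (not isolated)
Conditions: N-hydroxypyridine-2-thione, DCC, DMAP (cat.), CH2Cl2, 0 °C → rt, dark; then Bu3SnH (10 equiv, ca. 1 M), PhH, hν (W lamp), 10 °C
Reagents that add atoms: none
Why: Barton reductive decarboxylation removes the helper carboxyl; concentrated tin hydride should trap the secondary C14 radical before it can cyclise onto C15=C16, and the nucleophilic stannyl radical, unlike a thiyl radical, should not isomerise the electron-rich Z alkene.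

**Step 14**
Reactants: 26 ethyl (1E,5Z,8R,11E)-5,11-dimethyl-8-(6-methylhepta-1,5-dien-2-yl)cyclotetradeca-1,5,11-triene-1-carboxylate
Product: 27 (1E,5Z,8R,11E)-5,11-dimethyl-8-(6-methylhepta-1,5-dien-2-yl)cyclotetradeca-1,5,11-triene-1-carboxylic acid
Conditions: LiOH, THF/MeOH/H2O, 50 °C; then 1 M HCl
Reagents that add atoms: lithium hydroxide [Li+].[OH-]
Why: Saponification of the conjugated ester under basic conditions, to which the isolated alkenes and the non-acidic allylic stereocentre C1 are inert.

**Compound list**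

1 | 3-(tert-butyldimethylsilyloxy)propanal | O=CCCO[Si](C)(C)C(C)(C)C | starting material
2 | isopropenylmagnesium bromide | CC(=C)[Mg]Br | starting material
3 | 5-(tert-butyldimethylsilyloxy)-2-methylpent-1-en-3-ol (racemic) | C=C(C)C(O)CCO[Si](C)(C)C(C)(C)C | intermediate
4 | trimethyl orthoacetate | CC(OC)(OC)OC | starting material
5 | methyl (4E)-7-(tert-butyldimethylsilyloxy)-4-methylhept-4-enoate | COC(=O)CC/C(C)=C/CCO[Si](C)(C)C(C)(C)C | intermediate
6 | methyl (4E)-7-hydroxy-4-methylhept-4-enoate | COC(=O)CC/C(C)=C/CCO | intermediate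
7 | methyl (4E)-7-iodo-4-methylhept-4-enoate | COC(=O)CC/C(C)=C/CCI | intermediate
8 | triethyl phosphonoacetate | CCOC(=O)CP(=O)(OCC)OCC | starting material
9 | 1-ethyl 9-methyl (5E)-2-(diethoxyphosphoryl)-6-methylnon-5-enedioate | CCOC(=O)C(CC/C=C(\C)CCC(=O)OC)P(=O)(OCC)OCC | intermediate
10 | neryl acetate | CC(=O)OC/C=C(/C)CCC=C(C)C | starting material
11 | secondary ozonide of neryl acetate at the 6,7-alkene | CC(=O)OC/C=C(/C)CCC1OOC(C)(C)O1 | intermediate
12 | (2Z)-3-methyl-6-oxohex-2-en-1-yl acetate | CC(=O)OC/C=C(/C)CCC=O | intermediate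
13 | ethyl (2E,6Z)-8-acetoxy-2-[(3E)-7-methoxy-4-methyl-7-oxohept-3-en-1-yl]-6-methylocta-2,6-dienoate | CC(=O)OC/C=C(/C)CC/C=C(/C(=O)OCC)CC/C=C(\C)CCC(=O)OC | intermediate
14 | 5-bromo-2-methylpent-2-ene | CC(C)=CCCBr | starting material
15 | prop-2-yn-1-ol | C#CCO | starting material
16 | (4-methylpent-3-en-1-yl)magnesium bromide | CC(C)=CCC[Mg]Br | intermediate
17 | (Z)-alkenylmagnesium bromide with bromomagnesium alkoxide, from anti-carbomagnesiation | Br[Mg]/C=C(\CO[Mg]Br)CCC=C(C)C | intermediate
18 | (2Z)-2-(4-methylpent-3-en-1-yl)-3-(tributylstannyl)prop-2-en-1-ol | CCCC[Sn](CCCC)(CCCC)/C=C(\CO)CCC=C(C)C | intermediate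
19 | ethyl (2E,6Z,9Z)-10-(hydroxymethyl)-2-[(3E)-7-methoxy-4-methyl-7-oxohept-3-en-1-yl]-6,14-dimethylpentadeca-2,6,9,13-tetraenoate | OC/C(CCC=C(C)C)=C\C/C=C(/C)CC/C=C(/C(=O)OCC)CC/C=C(\C)CCC(=O)OC | intermediate
20 | (4E,8E,12Z,15Z)-8-(ethoxycarbonyl)-16-(hydroxymethyl)-4,12,20-trimethylhenicosa-4,8,12,15,19-pentaenoic acid | OC/C(CCC=C(C)C)=C\C/C=C(/C)CC/C=C(/C(=O)OCC)CC/C=C(\C)CCC(=O)O | intermediate
21 | ethyl (3Z,6Z,10E,14E)-7,15-dimethyl-3-(4-methylpent-3-en-1-yl)-18-oxo-1-oxacyclooctadeca-3,6,10,14-tetraene-11-carboxylate | O=C1CC/C(C)=C/CC/C(C(=O)OCC)=C\CC/C(C)=C\C/C=C(CCC=C(C)C)\CO1 | intermediate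
22 | boron ketene acetal of 21 carrying the trans-1,3-bis[3,5-bis(trifluoromethyl)phenylsulfonyl]-4,5-diphenyl-1,3,2-diazaborolidin-2-yl group on oxygen (one enantiomer; the SMILES of 22 and 23 omit the stereocentres of this group) | C1(OB2N(S(=O)(=O)c3cc(cc(c3)C(F)(F)F)C(F)(F)F)C(c3ccccc3)C(c3ccccc3)N2S(=O)(=O)c2cc(cc(c2)C(F)(F)F)C(F)(F)F)=CC/C(C)=C/CC/C(C(=O)OCC)=C\CC/C(C)=C\C/C=C(CCC=C(C)C)\CO1 | intermediate
23 | acyloxyborane of 24 with the same diazaborolidine | C=C(CCC=C(C)C)[C@H]1C/C=C(/C)CC/C=C(/C(=O)OCC)CC/C=C(\C)CC1C(=O)OB1N(S(=O)(=O)c2cc(cc(c2)C(F)(F)F)C(F)(F)F)C(c2ccccc2)C(c2ccccc2)N1S(=O)(=O)c1cc(cc(c1)C(F)(F)F)C(F)(F)F | intermediate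
24 | (3E,7E,11Z,14S)-7-(ethoxycarbonyl)-3,11-dimethyl-14-(6-methylhepta-1,5-dien-2-yl)cyclotetradeca-3,7,11-triene-1-carboxylic acid (configuration at C1 of this name not specified) | C=C(CCC=C(C)C)[C@H]1C/C=C(/C)CC/C=C(/C(=O)OCC)CC/C=C(\C)CC1C(=O)O | intermediate
25 | 2-thioxopyridin-1(2H)-yl ester of 24 | C=C(CCC=C(C)C)[C@H]1C/C=C(/C)CC/C=C(/C(=O)OCC)CC/C=C(\C)CC1C(=O)ON1C=CC=CC1=S | intermediate
26 | ethyl (1E,5Z,8R,11E)-5,11-dimethyl-8-(6-methylhepta-1,5-dien-2-yl)cyclotetradeca-1,5,11-triene-1-carboxylate | C=C(CCC=C(C)C)[C@H]1C/C=C(/C)CC/C=C(/C(=O)OCC)CC/C=C(\C)CC1 | intermediate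
27 | (1E,5Z,8R,11E)-5,11-dimethyl-8-(6-methylhepta-1,5-dien-2-yl)cyclotetradeca-1,5,11-triene-1-carboxylic acid | C=C(CCC=C(C)C)[C@H]1C/C=C(/C)CC/C=C(/C(=O)O)CC/C=C(\C)CC1 | target

**Step count**

Total: 14 steps. Longest linear sequence: 12 steps (1, 2, 3, 4, 5, 7, 9, 10, 11, 12, 13, 14).

**Steps most likely to fail**

Step 12. Soft enolisation of the large lactone may stall, or a competing boat pathway or weak face discrimination by the boron ligand may erode the enantiomeric purity at C1. Fallback, setting out from 21: a silyl ketene acetal Ireland–Claisen rearrangement (LDA, TMSCl, THF, −78 °C → rt) should pass through the trimethylsilyl ketene acetal F1 and the racemic trimethylsilyl ester F2, which aqueous acid hydrolyses to the racemic ring-contracted acid F3. Preparative chromatography of F3 on a chiral stationary phase, pooling the fractions with the required configuration at the side-chain carbon, returns to the route at 24.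

Step 13. The C14 radical may undergo 1,2-vinyl migration (3-exo closure onto C15=C16 and reopening) or the chain carrier may add to the enoate before hydrogen transfer. Fallback, setting out from 24: activation with N-hydroxyphthalimide and DIC/DMAP gives the redox-active N-(acyloxy)phthalimide F4, which is reduced without a radical chain by nickel catalysis (NiCl2·6H2O, a bipyridine ligand, Zn, PhSiH3, THF/DMF/i-PrOH, 40 °C); this returns to the route at 26.

Step 9. Slow transmetallation may let the π-allylpalladium intermediate undergo syn/anti isomerisation, with loss of the Z geometry at C3=C4, or ionisation of the acetate may be sluggish. Fallback, setting out from 13 and 18: methanolysis (K2CO3 cat., MeOH, 0 °C) of 13 gives the allylic alcohol F5, and Corey–Kim chlorination (NCS, Me2S, CH2Cl2, −20 → 0 °C) gives the allylic chloride F6, which ionises fast. Stannane 18 is converted by n-BuLi (2.1 equiv, THF, −78 → −20 °C) and ZnCl2 into the alkenylzinc chloride lithium alkoxide F7, which transmetallates fast. Negishi coupling of F6 with F7 (Pd(PPh3)4, THF, rt, aqueous work-up) returns to the route at 19.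

**Further compounds**

F1 | step 12 | trimethylsilyl ketene acetal of lactone 21 | C1(O[Si](C)(C)C)=CC/C(C)=C/CC/C(C(=O)OCC)=C\CC/C(C)=C\C/C=C(CCC=C(C)C)\CO1
F2 | step 12 | racemic trimethylsilyl ester of the ring-contracted acid | C=C(CCC=C(C)C)C1C/C=C(/C)CC/C=C(/C(=O)OCC)CC/C=C(\C)CC1C(=O)O[Si](C)(C)C
F3 | step 12 | racemic ring-contracted acid | C=C(CCC=C(C)C)C1C/C=C(/C)CC/C=C(/C(=O)OCC)CC/C=C(\C)CC1C(=O)O
F4 | step 13 | 1,3-dioxoisoindolin-2-yl ester of 24 | C=C(CCC=C(C)C)[C@H]1C/C=C(/C)CC/C=C(/C(=O)OCC)CC/C=C(\C)CC1C(=O)ON1C(=O)c2ccccc2C1=O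
F5 | step 9 | ethyl (2E,6Z)-8-hydroxy-2-[(3E)-7-methoxy-4-methyl-7-oxohept-3-en-1-yl]-6-methylocta-2,6-dienoate | OC/C=C(/C)CC/C=C(/C(=O)OCC)CC/C=C(\C)CCC(=O)OC
F6 | step 9 | ethyl (2E,6Z)-8-chloro-2-[(3E)-7-methoxy-4-methyl-7-oxohept-3-en-1-yl]-6-methylocta-2,6-dienoate | ClC/C=C(/C)CC/C=C(/C(=O)OCC)CC/C=C(\C)CCC(=O)OC
F7 | step 9 | (Z)-alkenylzinc chloride lithium alkoxide from 18 | Cl[Zn]/C=C(\CO[Li])CCC=C(C)C
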